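I start with the easy step, the inventory.

left-handed substrate 20 mM; partner 20.0 mM (fed, over 80 min); protic impurity 20.0 mM; free catalyst 1.0 mM; right-handed substrate 20 mM; time 3.0 d

- at 3.0 d, what has stopped the reaction, if anything has (forward and back rates have come level / the partner has run out first / it is still moving / all of the left-handed substrate has reacted / no working catalyst is left)
- the left-handed product standing at 3.0 d, as a percentage of the left-handed substrate and right-handed substrate together charged
- the right-handed substrate standing at 3.0 d, as a percentage of the left-handed substrate and right-handed substrate together charged

- free catalyst is single-handed; left-handed substrate and right-handed substrate are mirror images of each other, charged as a racemate, each of them at the stated concentration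
- the reaction counts as stopped when no species that holds the left-handed substrate and right-handed substrate together changes by six tenths of a point or more over the second half of the time
- run time (flask): 3.0 d

Free catalyst binds each substrate reversibly, the left-handed one to catalyst intermediate A (67 M⁻¹) and the right-handed one to catalyst intermediate B (30 M⁻¹). Partner then turns each intermediate into its product and frees the catalyst, or is lost to the protic impurity. Bound substrate comes off at 0.284 s⁻¹, faster than partner takes the intermediate even at its whole charge. So I treat binding as equilibrated, and at the start intermediate A holds 0.456 mM.

Now I follow one partner molecule to its fork. It meets intermediate A with constant 0.71 M⁻¹ s⁻¹ or the impurity with 0.029 M⁻¹ s⁻¹. Both losses are pseudo-first-order in partner, so its concentration cancels from the odds. The arm through intermediate B is much slower, and I drop it. The starting chance of making left-handed product is 35.8 %, which turns 20.0 mM into 7.16 mM. The weak link is that the odds drift as left-handed substrate and impurity are consumed, so I reforge the chance at half of each expected loss: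

| | left-handed substrate | impurity | intermediate A | chance |
|---|---|---|---|---|
| start | 20 mM | 20.0 mM | 0.456 mM | 35.8 % |
| midway | 16.4 mM | 13.6 mM | 0.407 mM | 42.3 % |

This midway chance φ, the share of partner molecules ending as left-handed product, gives 8.47 mM, or 21.2 % of the substrate charged. Partner's midway half-life is 0.282 h, and with the 80 min feed that is much shorter than the run. Its charge is also smaller than left-handed substrate and impurity together, so I commit to partner as limiting reagent, its 20.0 mM consumed. Once partner is consumed, left-handed substrate stands near 11.5 mM, so I reckon 0.253 mM bound as intermediate B at the end. With a little more converted at the midway ratio of the two arms, right-handed substrate stands at 49.1 %.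

The forecast says the partner has run out first, with 20.6 % of left-handed product and 49.1 % of right-handed substrate, a product figure below mine. Its ground, speaking of the protic impurity, is that “its pseudo-first-order sink is comparable to the catalytic one”.

    free catalyst + left-handed substrate ⇌ catalyst intermediate A (K1 = 67 M⁻¹, k1 = 19 M⁻¹ s⁻¹)
    free catalyst + right-handed substrate ⇌ catalyst intermediate B (K2 = 30 M⁻¹, k2 = 10 M⁻¹ s⁻¹)
    partner + catalyst intermediate A → free catalyst + left-handed product (k3 = 0.71 M⁻¹ s⁻¹)
    partner + catalyst intermediate B → free catalyst + right-handed product (k4 = 0.015 M⁻¹ s⁻¹)
    partner + protic impurity → quenched reagent (k5 = 0.029 M⁻¹ s⁻¹)

The flask gives the same verdict, the partner has run out first, with 20.6 % of left-handed product, 49.1 % of right-handed substrate and 0 % of the partner left at 3.00 d. With the impurity's step struck out, left-handed product stands at 48.4 %. The other arm of φ gives 11.5 mM of quenched reagent, and this flask holds 11.6 mM. For the neighbour charged with 1.7 mM of free catalyst, I scale the odds φ/(1−φ) by the catalyst ratio, which gives 55.5 %. Recentring midway gives 50.2 %, hence 25.1 % product. That neighbour gives 25.3 %.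

All constants are those of an exercise; what happens was integrated by code.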